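The route rests on assembling flavone ring A'' (C4a''–C8a'', a phloroglucinol ring with oxygens on C5'', C7'' and C8a'') around the C8''–C3' biaryl bond, which is carried in from the start as an aryl–alkyne bond. A Danheiser benzannulation of 3-ethoxycyclobutenone with an aryl triisopropylsiloxyalkyne makes C8''–C8a'' and C6''–C7'', closes ring A'' and leaves its three oxygens distinguished as OH, OSi and OEt, with the ring B aryl held between the first two. The precursor is the siloxyalkyne derived from benzyl-protected, acetal-masked 5-formylsalicylic acid. The pyranone is then fused at the free phenol, and the (2S)-flavanone is closed last from a chalcone.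

Key step: step 4

Atom labels: flavanone unit unprimed (ring B = C1'–C6'), flavone unit double-primed, its 2-aryl ring triple-primed. ArB = 2-(benzyloxy)-5-(1,3-dioxolan-2-yl)phenyl; FlBn = 7-(benzyloxy)-2-[4-(benzyloxy)phenyl]-5-hydroxy-4-oxo-4H-chromen-8-yl.

Remark: the facial sense of the cinchona thiourea in step 12 is not assumed by analogy; the quinidine-derived catalyst is written, and its quinine-derived pseudo-enantiomer, N-[3,5-bis(trifluoromethyl)phenyl]-N'-[(8α,9S)-6'-methoxycinchonan-9-yl]thiourea, takes its place if a trial on a simple 2',6'-dihydroxychalcone shows closure on the Re face.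

**Step 1**  
Reactants: 1 5-formylsalicylic acid  
Product: 2 benzyl 2-(benzyloxy)-5-formylbenzoate  
Conditions: BnBr (2.4 equiv), K2CO3 (3 equiv), DMF, 60 °C  
Reagents that add atoms: benzyl bromide, `BrCc1ccccc1`  
Why: Carboxylate and phenoxide are both O-alkylated by the benzylic bromide (Williamson etherification and ester formation in one operation), while the non-enolisable aldehyde is inert to carbonate.

**Step 2**  
Reactants: 2 benzyl 2-(benzyloxy)-5-formylbenzoate  
Product: 3 benzyl 2-(benzyloxy)-5-(1,3-dioxolan-2-yl)benzoate  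
Conditions: HOCH2CH2OH (3 equiv), TsOH·H2O (5 mol %), PhMe, reflux, Dean–Stark trap  
Reagents that add atoms: ethylene glycol, `OCCO`  
Why: Acid-catalysed acetalisation with azeotropic removal of water masks the aldehyde against the organolithium reagents of steps 3 and 6, the ortho-substituted aryl ester being too slow to transesterify under these conditions.

**Step 3**  
Reactants: 3 benzyl 2-(benzyloxy)-5-(1,3-dioxolan-2-yl)benzoate  
Product: 6 triisopropyl[(ArB-ethynyl)oxy]silane, via dibromomethyl ketone enolate 4 (not isolated), via lithium ynolate 5 (not isolated)  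
Conditions: CH2Br2 (2.2 equiv), lithium 2,2,6,6-tetramethylpiperidide (2.1 equiv), THF, −78 °C; add 3; LiN(SiMe3)2 (2 equiv), −78 → −20 °C; n-BuLi (4 equiv), −78 → 20 °C; iPr3SiOTf (2.5 equiv), −78 → 0 °C  
Reagents that add atoms: dibromomethane, `BrCBr`; triisopropylsilyl trifluoromethanesulfonate, `CC(C)[Si](OS(=O)(=O)C(F)(F)F)(C(C)C)C(C)C`  
Why: This is the Kowalski ester homologation halted at the ynolate, in which acylation of dibromomethyllithium gives enolate 4, bromine–lithium exchange triggers the 1,2-aryl shift to ynolate 5, and the bulky silyl triflate is taken up at oxygen rather than carbon to give the ynol ether.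

**Step 4**  
Reactants: 6 triisopropyl[(ArB-ethynyl)oxy]silane; 7 3-ethoxycyclobut-2-en-1-one  
Product: 12 2-ArB-5-ethoxy-3-[(triisopropylsilyl)oxy]phenol, via ethoxyvinylketene 8 (not isolated), via vinylcyclobutenone 9 (not isolated), via dienylketene 10 (not isolated), via cyclohexadienone 11 (not isolated)  
Conditions: 7 (1.5 equiv, in two portions), PhMe, 110 °C, sealed tube  
Reagents that add atoms: none  
Why: Heating cleaves the C1–C4 bond of 7 in a 4π electrocyclic opening to the vinylketene 8, whose ketene C=C adds to the electron-rich alkyne in a [2+2] step that makes C8''–C8a'' and C6''–C7'' and gives cyclobutenone 9. A second 4π opening turns 9 into the cis-dienylketene 10, which closes ring A'' by a thermal disrotatory 6π electrocyclisation (bond C4a''–C8a'') to dienone 11 and enolises to the phenol. The closest known reaction type is the Danheiser benzannulation of cyclobutenones with trialkylsiloxyalkynes to resorcinol monosilyl ethers. No stereocentre remains, since the one in 9 is lost on ring opening. The step must be regioselective, and should be, because the oxygen lone pair makes the aryl-bearing alkyne carbon the nucleophile that attacks the central ketene carbon. This places the aryl group between the hydroxyl (C8a'') and the silyloxy group (C7'') and leaves the ethoxy group on C5''.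

**Step 5**  
Reactants: 12 2-ArB-5-ethoxy-3-[(triisopropylsilyl)oxy]phenol  
Product: 14 3-ArB-6-ethoxy-2-hydroxy-4-[(triisopropylsilyl)oxy]benzaldehyde, via salicyl alcohol 13 (not isolated)  
Conditions: MgCl2 (2 equiv), Et3N (4 equiv), (CH2O)n (6 equiv), MeCN, 80 °C; aq. NH4Cl  
Reagents that add atoms: formaldehyde (as paraformaldehyde), `C=O`  
Why: The magnesium phenoxide directs formaldehyde to the only open ortho carbon (C4a''), and the benzylic alkoxide 13 is oxidised by hydride transfer to a second formaldehyde (Casnati–Skattebøl ortho-formylation), under conditions mild enough for the acetal, the silyl ether and the benzyl ether.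

**Step 6**  
Reactants: 14 3-ArB-6-ethoxy-2-hydroxy-4-[(triisopropylsilyl)oxy]benzaldehyde; 15 1-(benzyloxy)-4-ethynylbenzene  
Product: 17 1-{3-ArB-6-ethoxy-2-hydroxy-4-[(triisopropylsilyl)oxy]phenyl}-3-[4-(benzyloxy)phenyl]prop-2-yn-1-one, via propargylic alcohol 16 (not isolated)  
Conditions: 15 (3.2 equiv), n-BuLi (3.0 equiv), THF, −78 °C; add 14, −78 → 0 °C; aq. NH4Cl; crude alcohol, MnO2 (20 equiv), CH2Cl2, 20 °C  
Reagents that add atoms: none  
Why: Excess lithium acetylide first deprotonates the phenol and then adds to the formyl group (1,2-addition), and MnO2 oxidises the doubly activated benzylic propargylic alcohol 16, whose carbinol centre is formed racemic and erased at once, to the hydrogen-bonded ynone.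

**Step 7**  
Reactants: 17 the ynone of step 6  
Product: 19 4-(benzyloxy)-3-{2-[4-(benzyloxy)phenyl]-5-ethoxy-4-oxo-7-[(triisopropylsilyl)oxy]-4H-chromen-8-yl}benzaldehyde, via flavone acetal 18 (not isolated)  
Conditions: 4-(dimethylamino)pyridine (0.2 equiv), DMF, 40 °C; then 1 M aq. HCl, THF, 20 °C  
Reagents that add atoms: water, `O`  
Why: The aminopyridine adds to the β-carbon of the ynone and is displaced by the neighbouring phenol in an addition–elimination sequence, which enforces 6-endo closure to the pyranone over 5-exo closure to an aurone (nucleophile-catalysed oxa-Michael cyclisation of o-alkynoylphenols), and dilute acid then hydrolyses the electron-rich aryl dioxolane without touching the aryl silyl ether.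

**Step 8**  
Reactants: 19 the flavone aldehyde of step 7  
Product: 20 4-hydroxy-3-{5-hydroxy-2-(4-hydroxyphenyl)-4-oxo-7-[(triisopropylsilyl)oxy]-4H-chromen-8-yl}benzaldehyde  
Conditions: BCl3 (1 M in CH2Cl2, 8 equiv), C6HMe5 (2.5 equiv), CH2Cl2, −78 °C, then 0 → 20 °C; MeOH, then aq. NaHCO3  
Reagents that add atoms: none  
Why: BCl3 removes both benzyl groups at −78 °C, pentamethylbenzene intercepting the benzyl cations before they can alkylate ring A'', and on warming cleaves the ethyl ether at O5'' through its boron chelate with the C4'' carbonyl (chelation-assisted dealkylation), a task placed here because the later flavanone could be racemised at C2 by a Lewis acid and carries a methyl ether that must stay; the aldehyde is returned on aqueous work-up and any desilylated material converges in step 9.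

**Step 9**  
Reactants: 20 the trihydroxy aldehyde of step 8  
Product: 21 4-(benzyloxy)-3-(FlBn)benzaldehyde  
Conditions: BnBr (3.3 equiv), K2CO3 (3 equiv), CsF (1.5 equiv), DMF, 20 °C  
Reagents that add atoms: benzyl bromide, `BrCc1ccccc1`  
Why: Carbonate deprotonates the two non-chelated phenols and fluoride releases the C7'' phenoxide from silicon, all three being benzylated in situ (Williamson etherification), whereas the C5'' hydroxyl, hydrogen-bonded to the C4'' carbonyl, is too poor a nucleophile to compete and would in any case be freed again in step 13.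

**Step 10**  
Reactants: 22 1-(2,6-dihydroxy-4-methoxyphenyl)ethan-1-one  
Product: 23 1-[2-hydroxy-4-methoxy-6-(methoxymethoxy)phenyl]ethan-1-one  
Conditions: MeOCH2Cl (1.1 equiv), K2CO3 (2 equiv), acetone, 0 → 20 °C  
Reagents that add atoms: chloromethyl methyl ether, `COCCl`  
Why: Under mild carbonate conditions only the hydroxyl that is not hydrogen-bonded to the acetyl group is O-alkylated, which keeps the ketone from forming a sluggish trianion in the aldol step yet leaves a group that dilute acid removes.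

**Step 11**  
Reactants: 21 4-(benzyloxy)-3-(FlBn)benzaldehyde; 23 1-[2-hydroxy-4-methoxy-6-(methoxymethoxy)phenyl]ethan-1-one  
Product: 26 (2E)-3-[4-(benzyloxy)-3-(FlBn)phenyl]-1-(2,6-dihydroxy-4-methoxyphenyl)prop-2-en-1-one, via aldol adduct 24 (not isolated), via methoxymethyl chalcone 25 (not isolated)  
Conditions: 23 (1.5 equiv), KOH (10 equiv), EtOH/THF, 20 °C; then conc. HCl to pH 1, MeOH, 45 °C  
Reagents that add atoms: none  
Why: Hydroxide-mediated Claisen–Schmidt condensation proceeds by aldol addition to 24 and E1cB dehydration to the E-enone 25, and acidifying the same pot hydrolyses the carbonyl-flanked methoxymethyl acetal at a temperature at which acid-catalysed closure of the chalcone is still slow.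

**Step 12**  
Reactants: 26 the 2',6'-dihydroxychalcone of step 11  
Product: 27 (2S)-2-[4-(benzyloxy)-3-(FlBn)phenyl]-5-hydroxy-7-methoxy-2,3-dihydro-4H-chromen-4-one  
Conditions: N-[3,5-bis(trifluoromethyl)phenyl]-N'-[(9R)-6'-methoxycinchonan-9-yl]thiourea (10 mol %), PhMe/CHCl3, −20 °C  
Reagents that add atoms: none  
Why: In this organocatalytic intramolecular oxa-Michael addition the quinuclidine nitrogen takes the proton of the ring A hydroxyl that is not chelated to the carbonyl while the thiourea binds the enone oxygen, so that the phenoxide closes 6-endo on one face of C-β inside a chiral ion pair, attack on the Si face giving the S configuration at C2, and the hydrogen bond kept between O5–H and the C4 carbonyl should make the closure effectively irreversible at −20 °C.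

**Step 13**  
Reactants: 27 the tribenzyl (2S)-flavanone of step 12  
Product: 28 (2S)-2-{3-[5,7-dihydroxy-2-(4-hydroxyphenyl)-4-oxo-4H-chromen-8-yl]-4-hydroxyphenyl}-5-hydroxy-7-methoxy-2,3-dihydro-4H-chromen-4-one (CNP0107492.1)  
Conditions: H2 (1 atm), palladium on carbon (Pd/C, 10 wt %), THF/MeOH, 20 °C  
Reagents that add atoms: none  
Why: Hydrogenolysis of the three aryl benzyl ethers over palladium is neutral, so neither base-induced retro-oxa-Michael opening nor acid-induced ionisation at C2 can racemise the flavanone, and the methyl ether, both carbonyls and the flavone double bond should not be reduced at one atmosphere.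

**Compound list**

```
1 | 5-formyl-2-hydroxybenzoic acid (5-formylsalicylic acid) | O=Cc1ccc(O)c(C(=O)O)c1 | starting material
2 | benzyl 2-(benzyloxy)-5-formylbenzoate | O=Cc1ccc(OCc2ccccc2)c(C(=O)OCc2ccccc2)c1 | intermediate
3 | benzyl 2-(benzyloxy)-5-(1,3-dioxolan-2-yl)benzoate | O=C(OCc1ccccc1)c1cc(C2OCCO2)ccc1OCc1ccccc1 | intermediate
4 | 1-[2-(benzyloxy)-5-(1,3-dioxolan-2-yl)phenyl]-2,2-dibromoethan-1-one (present as its lithium enolate) | O=C(C(Br)Br)c1cc(C2OCCO2)ccc1OCc1ccccc1 | intermediate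
5 | lithium 2-[2-(benzyloxy)-5-(1,3-dioxolan-2-yl)phenyl]ethynolate | [Li+].[O-]C#Cc1cc(C2OCCO2)ccc1OCc1ccccc1 | intermediate
6 | ({[2-(benzyloxy)-5-(1,3-dioxolan-2-yl)phenyl]ethynyl}oxy)tri(propan-2-yl)silane | CC(C)[Si](OC#Cc1cc(C2OCCO2)ccc1OCc1ccccc1)(C(C)C)C(C)C | intermediate
7 | 3-ethoxycyclobut-2-en-1-one | CCOC1=CC(=O)C1 | starting material
8 | 3-ethoxybuta-1,3-dien-1-one | C=C(OCC)C=C=O | intermediate
9 | racemic 2-[2-(benzyloxy)-5-(1,3-dioxolan-2-yl)phenyl]-4-(1-ethoxyethenyl)-3-[(triisopropylsilyl)oxy]cyclobut-2-en-1-one | O=C1C(c2cc(C3OCCO3)ccc2OCc2ccccc2)=C(O[Si](C(C)C)(C(C)C)C(C)C)C1C(=C)OCC | intermediate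
10 | (3E)-2-[2-(benzyloxy)-5-(1,3-dioxolan-2-yl)phenyl]-5-ethoxy-3-[(triisopropylsilyl)oxy]hexa-1,3,5-trien-1-one | O=C=C(c1cc(C2OCCO2)ccc1OCc1ccccc1)/C(O[Si](C(C)C)(C(C)C)C(C)C)=C\C(=C)OCC | intermediate
11 | 2-[2-(benzyloxy)-5-(1,3-dioxolan-2-yl)phenyl]-5-ethoxy-3-[(triisopropylsilyl)oxy]cyclohexa-2,4-dien-1-one | O=C1CC(OCC)=CC(O[Si](C(C)C)(C(C)C)C(C)C)=C1c1cc(C2OCCO2)ccc1OCc1ccccc1 | intermediate
12 | 2-[2-(benzyloxy)-5-(1,3-dioxolan-2-yl)phenyl]-5-ethoxy-3-[(triisopropylsilyl)oxy]phenol | CCOc1cc(O)c(-c2cc(C3OCCO3)ccc2OCc2ccccc2)c(O[Si](C(C)C)(C(C)C)C(C)C)c1 | intermediate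
13 | 2-[2-(benzyloxy)-5-(1,3-dioxolan-2-yl)phenyl]-5-ethoxy-6-(hydroxymethyl)-3-[(triisopropylsilyl)oxy]phenol | CCOc1cc(O[Si](C(C)C)(C(C)C)C(C)C)c(-c2cc(C3OCCO3)ccc2OCc2ccccc2)c(O)c1CO | intermediate
14 | 3-[2-(benzyloxy)-5-(1,3-dioxolan-2-yl)phenyl]-6-ethoxy-2-hydroxy-4-[(triisopropylsilyl)oxy]benzaldehyde | CCOc1cc(O[Si](C(C)C)(C(C)C)C(C)C)c(-c2cc(C3OCCO3)ccc2OCc2ccccc2)c(O)c1C=O | intermediate
15 | 1-(benzyloxy)-4-ethynylbenzene | C#Cc1ccc(OCc2ccccc2)cc1 | starting material
16 | racemic 1-{3-[2-(benzyloxy)-5-(1,3-dioxolan-2-yl)phenyl]-6-ethoxy-2-hydroxy-4-[(triisopropylsilyl)oxy]phenyl}-3-[4-(benzyloxy)phenyl]prop-2-yn-1-ol | CCOc1cc(O[Si](C(C)C)(C(C)C)C(C)C)c(-c2cc(C3OCCO3)ccc2OCc2ccccc2)c(O)c1C(O)C#Cc1ccc(OCc2ccccc2)cc1 | intermediate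
17 | 1-{3-[2-(benzyloxy)-5-(1,3-dioxolan-2-yl)phenyl]-6-ethoxy-2-hydroxy-4-[(triisopropylsilyl)oxy]phenyl}-3-[4-(benzyloxy)phenyl]prop-2-yn-1-one | CCOc1cc(O[Si](C(C)C)(C(C)C)C(C)C)c(-c2cc(C3OCCO3)ccc2OCc2ccccc2)c(O)c1C(=O)C#Cc1ccc(OCc2ccccc2)cc1 | intermediate
18 | 8-[2-(benzyloxy)-5-(1,3-dioxolan-2-yl)phenyl]-2-[4-(benzyloxy)phenyl]-5-ethoxy-7-[(triisopropylsilyl)oxy]-4H-chromen-4-one | CCOc1cc(O[Si](C(C)C)(C(C)C)C(C)C)c(-c2cc(C3OCCO3)ccc2OCc2ccccc2)c2oc(-c3ccc(OCc4ccccc4)cc3)cc(=O)c12 | intermediate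
19 | 4-(benzyloxy)-3-{2-[4-(benzyloxy)phenyl]-5-ethoxy-4-oxo-7-[(triisopropylsilyl)oxy]-4H-chromen-8-yl}benzaldehyde | CCOc1cc(O[Si](C(C)C)(C(C)C)C(C)C)c(-c2cc(C=O)ccc2OCc2ccccc2)c2oc(-c3ccc(OCc4ccccc4)cc3)cc(=O)c12 | intermediate
20 | 4-hydroxy-3-{5-hydroxy-2-(4-hydroxyphenyl)-4-oxo-7-[(triisopropylsilyl)oxy]-4H-chromen-8-yl}benzaldehyde | O=Cc1ccc(O)c(-c2c(O[Si](C(C)C)(C(C)C)C(C)C)cc(O)c3c(=O)cc(-c4ccc(O)cc4)oc23)c1 | intermediate
21 | 4-(benzyloxy)-3-{7-(benzyloxy)-2-[4-(benzyloxy)phenyl]-5-hydroxy-4-oxo-4H-chromen-8-yl}benzaldehyde | O=Cc1ccc(OCc2ccccc2)c(-c2c(OCc3ccccc3)cc(O)c3c(=O)cc(-c4ccc(OCc5ccccc5)cc4)oc23)c1 | intermediate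
22 | 1-(2,6-dihydroxy-4-methoxyphenyl)ethan-1-one | CC(=O)c1c(O)cc(OC)cc1O | starting material
23 | 1-[2-hydroxy-4-methoxy-6-(methoxymethoxy)phenyl]ethan-1-one | CC(=O)c1c(O)cc(OC)cc1OCOC | intermediate
24 | racemic 3-(4-(benzyloxy)-3-{7-(benzyloxy)-2-[4-(benzyloxy)phenyl]-5-hydroxy-4-oxo-4H-chromen-8-yl}phenyl)-3-hydroxy-1-[2-hydroxy-4-methoxy-6-(methoxymethoxy)phenyl]propan-1-one | COCOc1cc(OC)cc(O)c1C(=O)CC(O)c1ccc(OCc2ccccc2)c(-c2c(OCc3ccccc3)cc(O)c3c(=O)cc(-c4ccc(OCc5ccccc5)cc4)oc23)c1 | intermediate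
25 | (2E)-3-(4-(benzyloxy)-3-{7-(benzyloxy)-2-[4-(benzyloxy)phenyl]-5-hydroxy-4-oxo-4H-chromen-8-yl}phenyl)-1-[2-hydroxy-4-methoxy-6-(methoxymethoxy)phenyl]prop-2-en-1-one | COCOc1cc(OC)cc(O)c1C(=O)/C=C/c1ccc(OCc2ccccc2)c(-c2c(OCc3ccccc3)cc(O)c3c(=O)cc(-c4ccc(OCc5ccccc5)cc4)oc23)c1 | intermediate
26 | (2E)-3-(4-(benzyloxy)-3-{7-(benzyloxy)-2-[4-(benzyloxy)phenyl]-5-hydroxy-4-oxo-4H-chromen-8-yl}phenyl)-1-(2,6-dihydroxy-4-methoxyphenyl)prop-2-en-1-one | COc1cc(O)c(C(=O)/C=C/c2ccc(OCc3ccccc3)c(-c3c(OCc4ccccc4)cc(O)c4c(=O)cc(-c5ccc(OCc6ccccc6)cc5)oc34)c2)c(O)c1 | intermediate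
27 | (2S)-2-(4-(benzyloxy)-3-{7-(benzyloxy)-2-[4-(benzyloxy)phenyl]-5-hydroxy-4-oxo-4H-chromen-8-yl}phenyl)-5-hydroxy-7-methoxy-2,3-dihydro-4H-chromen-4-one | COc1cc(O)c2c(c1)O[C@H](c1ccc(OCc3ccccc3)c(-c3c(OCc4ccccc4)cc(O)c4c(=O)cc(-c5ccc(OCc6ccccc6)cc5)oc34)c1)CC2=O | intermediate
28 | (2S)-2-{3-[5,7-dihydroxy-2-(4-hydroxyphenyl)-4-oxo-4H-chromen-8-yl]-4-hydroxyphenyl}-5-hydroxy-7-methoxy-2,3-dihydro-4H-chromen-4-one | COc1cc(O)c2c(c1)O[C@H](c1ccc(O)c(-c3c(O)cc(O)c4c(=O)cc(-c5ccc(O)cc5)oc34)c1)CC2=O | target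
```

**Step count**

Total steps: 13. Longest linear sequence: 12 steps (1–9 and 11–13); step 10 is a one-step side branch.

**Steps most likely to fail**

Step 4. The donor-stabilised cyclobutenone may open only at a temperature at which the ynol ether isomerises to a silylketene, and the vinylketene may be lost to O-acylation of the product phenol or to self-condensation. The fallback sets out from 6 and returns at 12, and makes the same ketene 8 at 20 °C by photochemical Wolff rearrangement instead of thermal ring opening. 1-Ethoxyvinyllithium (ethyl vinyl ether, t-BuLi, THF, −78 → 0 °C) is acylated with N-methoxy-N-methylacetamide to 3-ethoxybut-3-en-2-one F1. Detrifluoroacetylative diazo transfer (LiN(SiMe3)2, CF3CO2CH2CF3, THF, −78 °C; then MsN3, Et3N, MeCN/H2O) gives 1-diazo-3-ethoxybut-3-en-2-one F2. Irradiation of F2 with 6 (CH2Cl2, 300 nm, 20 °C), then brief warming (PhMe, 80 °C), should lead through 9, 10 and 11 to 12.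

Step 12. Facial discrimination in the chiral ion pair may be weak, uncatalysed closure may compete, and slow base-mediated ring opening and reclosure of the product may erode the enantiomeric purity further. The fallback sets out from 26 and returns at 27, and replaces asymmetric closure by closure without stereocontrol followed by catalytic kinetic resolution. NaOAc in EtOH at reflux should give the racemate of 27 F3. Noyori asymmetric transfer hydrogenation (RuCl(p-cymene)[(R,R)-TsNCH(Ph)CH(Ph)NH2], HCO2H/Et3N 5:2, EtOAc, 20 °C) is run to just past half conversion. By the usual sense of this catalyst it should reduce the (2R)-ketone to the cis-(2R,4R)-flavan-4-ol F4 and leave (2S)-27, which is separated by chromatography.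

Step 3. Bromine–lithium exchange or aryl migration may be incomplete on the ortho-alkoxy substrate, silylation may occur at carbon to give a silylketene, and the ynol ether may hydrolyse during isolation. The fallback sets out from 3 and returns at 6, and reaches ynolate 5 by oxidation of a lithium acetylide instead of carbenoid rearrangement. Ester 3 is reduced (LiAlH4, THF, 0 °C) to [2-(benzyloxy)-5-(1,3-dioxolan-2-yl)phenyl]methanol F5 and oxidised (MnO2, CH2Cl2) to 2-(benzyloxy)-5-(1,3-dioxolan-2-yl)benzaldehyde F6. Ohira–Bestmann homologation (dimethyl (1-diazo-2-oxopropyl)phosphonate, K2CO3, MeOH) gives 2-[4-(benzyloxy)-3-ethynylphenyl]-1,3-dioxolane F7. Deprotonation (LiN(SiMe3)2, THF, −78 °C) and oxygen transfer from lithium tert-butyl peroxide (t-BuOOH, LiN(SiMe3)2; −78 → 0 °C) should give 5, which is silylated with iPr3SiOTf as in step 3.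

**Further compounds**

```
F1 | step 4 | 3-ethoxybut-3-en-2-one | C=C(OCC)C(C)=O
F2 | step 4 | 1-diazo-3-ethoxybut-3-en-2-one | C=C(OCC)C(=O)C=[N+]=[N-]
F3 | step 12 | racemic 2-(4-(benzyloxy)-3-{7-(benzyloxy)-2-[4-(benzyloxy)phenyl]-5-hydroxy-4-oxo-4H-chromen-8-yl}phenyl)-5-hydroxy-7-methoxy-2,3-dihydro-4H-chromen-4-one | COc1cc(O)c2c(c1)OC(c1ccc(OCc3ccccc3)c(-c3c(OCc4ccccc4)cc(O)c4c(=O)cc(-c5ccc(OCc6ccccc6)cc5)oc34)c1)CC2=O
F4 | step 12 | (2R,4R)-2-(4-(benzyloxy)-3-{7-(benzyloxy)-2-[4-(benzyloxy)phenyl]-5-hydroxy-4-oxo-4H-chromen-8-yl}phenyl)-7-methoxy-3,4-dihydro-2H-chromene-4,5-diol | COc1cc(O)c2c(c1)O[C@@H](c1ccc(OCc3ccccc3)c(-c3c(OCc4ccccc4)cc(O)c4c(=O)cc(-c5ccc(OCc6ccccc6)cc5)oc34)c1)C[C@H]2O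
F5 | step 3 | [2-(benzyloxy)-5-(1,3-dioxolan-2-yl)phenyl]methanol | OCc1cc(C2OCCO2)ccc1OCc1ccccc1
F6 | step 3 | 2-(benzyloxy)-5-(1,3-dioxolan-2-yl)benzaldehyde | O=Cc1cc(C2OCCO2)ccc1OCc1ccccc1
F7 | step 3 | 2-[4-(benzyloxy)-3-ethynylphenyl]-1,3-dioxolane | C#Cc1cc(C2OCCO2)ccc1OCc1ccccc1
```
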